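**Plan**
1. Numbering used here: lactone O1, C2(=O), C3, C4, C5(Me); side chain C1′ (carbinol) to C11′ (CH2 on the furan). Retrosynthetic cuts: C3′–C4′ (sp3–sp2 Negishi coupling) gives lactone bromide 8 and alkenyl iodide 21; C9′–C10′ of 21 (B-alkyl Suzuki coupling) releases 3-vinylfuran; lactone bonds C3–C4 and O1–C5 are cut together, back to an epoxy triflate and tert-butyl acetate.
2. Enabling feature: ring O1 sits on quaternary C5 next to the free hydroxyl on C1′, and ring C4 is a bare CH2. This is the imprint of a trans-2,3-epoxy alcohol whose CH2O carbon (C4) was alkylated by an acetate enolate and whose tertiary epoxide carbon (C5) was opened from the rear by the carboxyl oxygen, the epoxide oxygen remaining as the C1′ hydroxyl.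
3. Forward order: bromoalkene 1 → allylic alcohol → epoxy alcohol → triflate → one-flask alkylation/lactonisation (the only ring made in the route) → silyl ether 8. Separately: ynal 9 → diynol → iodoalkene → furan attached → iodoalkene 21. Then union of 8 with 21 and desilylation.
4. Stereochemistry: C5 (S) and C1′ (R) both come from one catalytic Sharpless epoxidation and are relayed in the key step (inversion at C5, retention at C1′). C6′ (S) comes from a catalytic asymmetric propargylation. The 8′E alkene comes from syn-carboalumination and the 4′E alkene from syn-hydrozirconation, both carried through the couplings with retention.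

Key step: step 4

Remark: the sense of induction in step 6 is assumed to follow that of this catalyst class with aryl and alkenyl aldehydes, so the (S)-acid is specified for the Si-face addition needed; if the sense proved opposite, the (R)-acid would be used.

**Step 1**
Reactants: 1 5-bromo-2-methylpent-2-ene
Product: 2 (E)-5-bromo-2-methylpent-2-en-1-ol
Conditions: SeO2 (cat.), salicylic acid (cat.), tBuOOH, CH2Cl2, rt
Reagents that add atoms: tert-butyl hydroperoxide CC(C)(C)OO (oxygen source, relayed through SeO2)
Why: Riley allylic oxidation (ene reaction, then [2,3]-sigmatropic shift) of a gem-dimethyl trisubstituted alkene should hydroxylate the methyl group trans to the chain and give the (E)-allylic alcohol, the primary bromide being inert.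

**Step 2**
Reactants: 2 (E)-5-bromo-2-methylpent-2-en-1-ol
Product: 3 [(2R,3R)-3-(2-bromoethyl)-2-methyloxiran-2-yl]methanol
Conditions: Ti(OiPr)4 (10 mol %), D-(−)-diethyl tartrate (12 mol %), tBuOOH, 4 Å molecular sieves, CH2Cl2, −20 °C
Reagents that add atoms: tert-butyl hydroperoxide CC(C)(C)OO
Why: Sharpless asymmetric epoxidation of an (E)-2-methylallylic alcohol, a standard substrate class; with the D-(−)-tartrate the oxygen should be delivered to the face that gives the (2R,3R)-epoxide, fixing both stereocentres of the lactone part in one catalytic event.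

**Step 3**
Reactants: 3 [(2R,3R)-3-(2-bromoethyl)-2-methyloxiran-2-yl]methanol
Product: 4 [(2R,3R)-3-(2-bromoethyl)-2-methyloxiran-2-yl]methyl trifluoromethanesulfonate
Conditions: Tf2O, 2,6-lutidine, CH2Cl2, −78 °C; used crude
Reagents that add atoms: trifluoromethanesulfonic anhydride O=S(=O)(OS(=O)(=O)C(F)(F)F)C(F)(F)F
Why: Sulfonylation of the primary alcohol under buffered cryogenic conditions should give the epoxy triflate without opening the epoxide; no stereocentre is touched.

**Step 4**
Reactants: 4 [(2R,3R)-3-(2-bromoethyl)-2-methyloxiran-2-yl]methyl trifluoromethanesulfonate; 5 tert-butyl acetate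
Product: 7 (S)-5-[(R)-3-bromo-1-hydroxypropyl]-5-methyldihydrofuran-2(3H)-one, via epoxy ester 6 (not isolated)
Conditions: LiN(iPr)2, 5, THF, −78 °C; then 4, −78 → −30 °C; then CF3CO2H (excess), CH2Cl2, 0 °C → rt, same flask
Reagents that add atoms: none
Why: The lithium enolate of 5 displaces the primary triflate of 4 by SN2 to give the γ,δ-epoxy ester 6 (C3–C4 bond); on acidification the ester carbonyl oxygen attacks the protonated trisubstituted epoxide at its tertiary carbon and the tert-butyl group leaves as 2-methylpropene (O1–C5 bond). The closest known reaction types are the alkylation of carbanions with 2,3-epoxy triflates and the acid-mediated lactonisation of γ,δ-epoxy esters. The butanolide closes in the 5-exo-tet mode. C5 is set by backside attack, so the (2R) epoxide carbon is inverted to 5S, while C1′ is the untouched epoxide carbon whose C–O bond is retained (1′R). The step needs chemoselectivity for the triflate over the epoxide and the primary bromide, which the leaving-group ranking at −78 °C should secure. It also needs 5-exo opening at the tertiary carbon rather than 6-endo opening at the secondary one, which ring size and the cation-stabilising methyl group on that carbon both favour.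

**Step 5**
Reactants: 7 (S)-5-[(R)-3-bromo-1-hydroxypropyl]-5-methyldihydrofuran-2(3H)-one
Product: 8 (S)-5-[(R)-3-bromo-1-(triethylsilyloxy)propyl]-5-methyldihydrofuran-2(3H)-one
Conditions: Et3SiOTf, 2,6-lutidine, CH2Cl2, −78 → 0 °C
Reagents that add atoms: triethylsilyl trifluoromethanesulfonate CC[Si](CC)(CC)OS(=O)(=O)C(F)(F)F
Why: Silylation of the hindered secondary alcohol with a silyl triflate masks the O–H before the organozinc is made; no stereocentre is affected.

**Step 6**
Reactants: 9 but-2-ynal; 10 allenylboronic acid pinacol ester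
Product: 12 (S)-hepta-1,5-diyn-4-ol, via pinacol borate 11 (not isolated)
Conditions: (S)-TRIP [(S)-3,3′-bis(2,4,6-triisopropylphenyl)-1,1′-binaphthyl-2,2′-diyl hydrogen phosphate] (10 mol %), 4 Å molecular sieves, toluene, 0 °C; aqueous work-up
Reagents that add atoms: none
Why: Chiral-phosphoric-acid-catalysed allenylboration (SE2′ propargylation through a closed six-membered transition state in which the acid binds the boronate oxygen and the formyl hydrogen) should add the propargyl group to the Si face of the ynal and set the carbinol as (S).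

**Step 7**
Reactants: 12 (S)-hepta-1,5-diyn-4-ol
Product: 14 (S,E)-1-iodo-2-methylhept-1-en-5-yn-4-ol, via alkenylalane 13 (not isolated)
Conditions: AlMe3 (3 equiv), Cp2ZrCl2 (0.3 equiv), CH2Cl2, 0 °C → rt; then I2, THF, −30 °C
Reagents that add atoms: trimethylaluminium C[Al](C)C; iodine II
Why: Zirconium-catalysed carboalumination (Negishi carboalumination) adds methyl and aluminium syn across the terminal alkyne with aluminium at the terminus, leaving the internal alkyne untouched, and iodinolysis with retention should give the (E)-iodoalkene.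

**Step 8**
Reactants: 14 (S,E)-1-iodo-2-methylhept-1-en-5-yn-4-ol
Product: 15 (S,E)-1-iodo-4-methoxy-2-methylhept-1-en-5-yne
Conditions: NaH, MeI, THF, 0 °C → rt
Reagents that add atoms: iodomethane CI
Why: Williamson etherification of the secondary alkoxide; the stereocentre is not involved and the iodoalkene has no β-hydrogen available for elimination.

**Step 9**
Reactants: 16 furan-3-carbaldehyde
Product: 17 3-vinylfuran
Conditions: Ph3PCH3Br, KOtBu, THF, 0 °C → rt; kept as a THF solution
Reagents that add atoms: methyltriphenylphosphonium bromide C[P+](c1ccccc1)(c1ccccc1)c1ccccc1.[Br-]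
Why: Wittig methylenation of the aromatic aldehyde should give the volatile vinylfuran, which is carried on in solution.

**Step 10**
Reactants: 17 3-vinylfuran; 15 (S,E)-1-iodo-4-methoxy-2-methylhept-1-en-5-yne
Product: 19 3-[(3E,6S)-6-methoxy-4-methylnon-3-en-7-yn-1-yl]furan, via alkylborane 18 (not isolated)
Conditions: 17, 9-BBN (slightly less than 1 equiv), THF, 0 °C → rt; then 15, PdCl2(dppf) (5 mol %), AsPh3, Cs2CO3, DMF–H2O, rt
Reagents that add atoms: none
Why: Anti-Markovnikov hydroboration of the vinyl group followed by B-alkyl Suzuki–Miyaura coupling with the alkenyl iodide should form the C9′–C10′ bond with retention of the (E) geometry; the internal alkyne does not react, and the palladium sits trans to the tether so it cannot cyclise onto it.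

**Step 11**
Reactants: 19 3-[(3E,6S)-6-methoxy-4-methylnon-3-en-7-yn-1-yl]furan
Product: 21 3-[(3E,6S,7E)-8-iodo-6-methoxy-4-methylnona-3,7-dien-1-yl]furan, via alkenylzirconocene 20 (not isolated)
Conditions: Cp2Zr(H)Cl (2 equiv), THF, rt; then I2, THF, −78 → 0 °C
Reagents that add atoms: iodine II
Why: Hydrozirconation adds Zr–H syn across the internal alkyne with zirconium on the less hindered, methyl-bearing carbon (away from the branched ether carbon), and iodinolysis with retention should give the (E)-2-iodoalkene; the trisubstituted alkene and the furan are inert to Cp2Zr(H)Cl.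

**Step 12**
Reactants: 8 (S)-5-[(R)-3-bromo-1-(triethylsilyloxy)propyl]-5-methyldihydrofuran-2(3H)-one; 21 3-[(3E,6S,7E)-8-iodo-6-methoxy-4-methylnona-3,7-dien-1-yl]furan
Product: 23 (S)-5-[(1R,4E,6S,8E)-11-(furan-3-yl)-6-methoxy-4,8-dimethyl-1-(triethylsilyloxy)undeca-4,8-dien-1-yl]-5-methyldihydrofuran-2(3H)-one, via alkylzinc bromide 22 (not isolated)
Conditions: 8, Zn dust, I2 (5 mol %), DMA, 70 °C; then 21, PdCl2(dppf) (5 mol %), THF–DMA, 40 °C
Reagents that add atoms: none
Why: Direct zinc insertion into the primary bromide tolerates the lactone and the silyl ether, and Negishi sp3–sp2 coupling of the alkylzinc with the alkenyl iodide should join the two fragments with retention of alkene geometry.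

**Step 13**
Reactants: 23 (S)-5-[(1R,4E,6S,8E)-11-(furan-3-yl)-6-methoxy-4,8-dimethyl-1-(triethylsilyloxy)undeca-4,8-dien-1-yl]-5-methyldihydrofuran-2(3H)-one
Product: 24 (S)-5-[(1R,4E,6S,8E)-11-(furan-3-yl)-1-hydroxy-6-methoxy-4,8-dimethylundeca-4,8-dien-1-yl]-5-methyldihydrofuran-2(3H)-one
Conditions: HF·pyridine, pyridine, THF, 0 °C → rt
Reagents that add atoms: none
Why: Buffered fluoride cleavage of the triethylsilyl ether should release the secondary alcohol without touching the lactone, the allylic methyl ether or the furan.

**Compound list**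
1 | 5-bromo-2-methylpent-2-ene | CC(C)=CCCBr | starting material
2 | (E)-5-bromo-2-methylpent-2-en-1-ol | OC/C(C)=C/CCBr | intermediate
3 | [(2R,3R)-3-(2-bromoethyl)-2-methyloxiran-2-yl]methanol | OC[C@@]1(C)O[C@@H]1CCBr | intermediate
4 | [(2R,3R)-3-(2-bromoethyl)-2-methyloxiran-2-yl]methyl trifluoromethanesulfonate | O=S(=O)(OC[C@@]1(C)O[C@@H]1CCBr)C(F)(F)F | intermediate
5 | tert-butyl acetate | CC(=O)OC(C)(C)C | starting material
6 | tert-butyl 3-[(2R,3R)-3-(2-bromoethyl)-2-methyloxiran-2-yl]propanoate | CC(C)(C)OC(=O)CC[C@@]1(C)O[C@@H]1CCBr | intermediate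
7 | (S)-5-[(R)-3-bromo-1-hydroxypropyl]-5-methyldihydrofuran-2(3H)-one | BrCC[C@@H](O)[C@]1(C)CCC(=O)O1 | intermediate
8 | (S)-5-[(R)-3-bromo-1-(triethylsilyloxy)propyl]-5-methyldihydrofuran-2(3H)-one | BrCC[C@@H](O[Si](CC)(CC)CC)[C@]1(C)CCC(=O)O1 | intermediate
9 | but-2-ynal | CC#CC=O | starting material
10 | allenylboronic acid pinacol ester (4,4,5,5-tetramethyl-2-(propa-1,2-dienyl)-1,3,2-dioxaborolane) | C=C=CB1OC(C)(C)C(C)(C)O1 | starting material
11 | 2-[(S)-hepta-1,5-diyn-4-yloxy]-4,4,5,5-tetramethyl-1,3,2-dioxaborolane | CC1(C)OB(O[C@H](C#CC)CC#C)OC1(C)C | intermediate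
12 | (S)-hepta-1,5-diyn-4-ol | O[C@H](C#CC)CC#C | intermediate
13 | dimethylaluminium (S,E)-1-(dimethylalumanyl)-2-methylhept-1-en-5-yn-4-olate | C[Al](C)O[C@H](C#CC)C/C(C)=C/[Al](C)C | intermediate
14 | (S,E)-1-iodo-2-methylhept-1-en-5-yn-4-ol | O[C@H](C#CC)C/C(C)=C/I | intermediate
15 | (S,E)-1-iodo-4-methoxy-2-methylhept-1-en-5-yne | CO[C@H](C#CC)C/C(C)=C/I | intermediate
16 | furan-3-carbaldehyde | O=Cc1ccoc1 | starting material
17 | 3-vinylfuran | C=Cc1ccoc1 | intermediate
18 | 9-[2-(furan-3-yl)ethyl]-9-borabicyclo[3.3.1]nonane | C1CC2CCCC(C1)B2CCc1ccoc1 | intermediate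
19 | 3-[(3E,6S)-6-methoxy-4-methylnon-3-en-7-yn-1-yl]furan | CO[C@H](C#CC)C/C(C)=C/CCc1ccoc1 | intermediate
20 | chlorobis(cyclopentadienyl)[(2E,4S,6E)-9-(furan-3-yl)-4-methoxy-6-methylnona-2,6-dien-2-yl]zirconium (Zr syn to H, cyclopentadienyl rings drawn σ-bound) | CO[C@H](/C=C(\C)[Zr](Cl)(C1C=CC=C1)C1C=CC=C1)C/C(C)=C/CCc1ccoc1 | intermediate
21 | 3-[(3E,6S,7E)-8-iodo-6-methoxy-4-methylnona-3,7-dien-1-yl]furan | CO[C@H](/C=C(\C)I)C/C(C)=C/CCc1ccoc1 | intermediate
22 | bromo{(R)-3-[(S)-2-methyl-5-oxotetrahydrofuran-2-yl]-3-(triethylsilyloxy)propyl}zinc | Br[Zn]CC[C@@H](O[Si](CC)(CC)CC)[C@]1(C)CCC(=O)O1 | intermediate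
23 | (S)-5-[(1R,4E,6S,8E)-11-(furan-3-yl)-6-methoxy-4,8-dimethyl-1-(triethylsilyloxy)undeca-4,8-dien-1-yl]-5-methyldihydrofuran-2(3H)-one | CO[C@H](/C=C(\C)CC[C@@H](O[Si](CC)(CC)CC)[C@]1(C)CCC(=O)O1)C/C(C)=C/CCc1ccoc1 | intermediate
24 | (S)-5-[(1R,4E,6S,8E)-11-(furan-3-yl)-1-hydroxy-6-methoxy-4,8-dimethylundeca-4,8-dien-1-yl]-5-methyldihydrofuran-2(3H)-one | CO[C@H](/C=C(\C)CC[C@@H](O)[C@]1(C)CCC(=O)O1)C/C(C)=C/CCc1ccoc1 | target

**Totals**
Total step count: 13. Longest linear sequence: 7 steps (1 → 2 → 3 → 4 → 5 → 12 → 13; the branch 6 → 7 → 8 → 10 → 11 → 12 → 13 is equally long).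

**Steps most likely to fail**

Step 4. The enolate may attack the epoxide or be O-alkylated instead of displacing the hindered primary triflate. In the acid stage the tertiary C–O bond may ionise before the carbonyl oxygen arrives, eroding the inversion, or a hydride shift may divert the epoxide to a ketone. The fallback uncouples chain extension from ring closure and sets out from 3. Oxidation with Dess–Martin periodinane (NaHCO3, CH2Cl2) should give (2S,3R)-3-(2-bromoethyl)-2-methyloxirane-2-carbaldehyde F1. Wittig reaction of F1 with tert-butyl (triphenylphosphoranylidene)acetate should give tert-butyl (E)-3-[(2R,3R)-3-(2-bromoethyl)-2-methyloxiran-2-yl]prop-2-enoate F2. Diimide reduction of the conjugated alkene (2-nitrobenzenesulfonohydrazide, Et3N, CH2Cl2) should then give isolated 6, where the fallback comes back to the route. Compound 6 is closed to 7 with a milder acid (camphorsulfonic acid, or BF3·OEt2 at −40 °C) that can be tuned for clean inversion.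

Step 11. Zirconium may add to the carbon next to the methoxy-bearing centre, after which β-alkoxide elimination would give an allene, or the iodine quench may attack the furan. The fallback sets out from 19 and relies on electronic rather than steric regiocontrol. Copper-catalysed syn-hydroboration (CuCl, NaOtBu, an N-heterocyclic carbene ligand, B2pin2, MeOH, THF) places boron on the carbon distal to the propargylic C–O bond and should give 3-[(3E,6S,7Z)-6-methoxy-4-methyl-8-(4,4,5,5-tetramethyl-1,3,2-dioxaborolan-2-yl)nona-3,7-dien-1-yl]furan F3. Iododeboronation with retention (aqueous NaOH, then I2, THF, 0 °C) should return to the route at 21.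

Step 12. Zinc insertion into the primary bromide may be slow or incomplete, the alkylzinc may be protonated by adventitious water, or the zinc halides may cleave the silyl ether at 70 °C. The fallback sets out from 8 and 21 and comes back at 23 in one operation with no pre-formed organometallic: a nickel-catalysed reductive cross-electrophile coupling (NiBr2·glyme, 4,4′-di-tert-butyl-2,2′-bipyridine, Mn powder, NaI, DMA, rt), in which the alkyl radical from 8 is captured by the alkenylnickel species from 21. No further compound arises (F0).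

**Further compounds**
F1 | step 4 | (2S,3R)-3-(2-bromoethyl)-2-methyloxirane-2-carbaldehyde | O=C[C@@]1(C)O[C@@H]1CCBr
F2 | step 4 | tert-butyl (E)-3-[(2R,3R)-3-(2-bromoethyl)-2-methyloxiran-2-yl]prop-2-enoate | CC(C)(C)OC(=O)/C=C/[C@@]1(C)O[C@@H]1CCBr
F3 | step 11 | 3-[(3E,6S,7Z)-6-methoxy-4-methyl-8-(4,4,5,5-tetramethyl-1,3,2-dioxaborolan-2-yl)nona-3,7-dien-1-yl]furan | CO[C@H](/C=C(\C)B1OC(C)(C)C(C)(C)O1)C/C(C)=C/CCc1ccoc1
F0 | step 12 | none | none
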